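Readings and results stem from a simulated flask with made-up constants; scatter was added.

- noon: left-handed substrate 0.20 M; right-handed substrate 0.20 M; partner 2 equiv; catalyst 2.5 mol%; run made earlier
- flask: left-handed substrate 0.10 M; partner 2.00 equiv; catalyst 2.5 mol%; right-handed substrate 0.10 M; time 15 h

noon run (percent of the left-handed substrate and right-handed substrate together charged): time / h: left-handed product / % = 0.167: 9; 0.500: 17; 0.833: 21; 1.33: 31; 2.00: 39; 2.50: 39; 3.00: 43

(each reading ± 1.5 percentage points)

- catalyst is single-handed; left-handed substrate and right-handed substrate are mirror images of each other, charged as a racemate, each of them at the stated concentration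
- no earlier run changes the charge of catalyst; that part of a forecast is a guess

- amount of left-handed product in percent of the left-handed substrate and right-handed substrate together charged, at 50 min, 4.0 h and 15 h

**Noon clock.** Read the noon run as a clock. Assume one step, first order in left-handed substrate, partner and catalyst. Partner is charged at as much as both substrates together, so the fraction y of both substrates that has become left-handed product obeys K t = 2 ln[(1 − y)/(1 − 2y)]. The single scattered reading of 39% at 2.00 h then gives K = 1.02 h⁻¹, the opening pseudo-first-order constant of the left-handed substrate, meaning the rate constant times the charged catalyst and partner concentrations. The new flask has the same equivalents and loading at 0.10 M instead of 0.20 M, so both concentrations in K drop together and the flask's constant is a quarter of the noon one, K′ = 0.255 h⁻¹, with the catalyst order a guess.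

**Time ladder.** The noon lifetime 0.980 h is shorter than the flask's lifetime τ = 3.92 h. At 50 min, well inside τ, this reckoning gives 9.16%. At 4.0 h, close to τ, it gives 28.5%. At 15 h, far beyond τ, it gives 46.0%, under the ceiling of 50.0% that the charged left-handed substrate sets for one step. The noon readings end at 43% after 3.00 h, short of τ.

**The forecast.** The forecast gives 11%, 32% and 47%, above this reckoning at each time, and it warns: “Partner order and catalyst order are both untested guesses”.

**The flask.** The flask gives 8.06%, 27.1% and 54.3%, the last above the ceiling, with 51% of the right-handed substrate charged still present at 15.0 h.

    partner + catalyst + right-handed substrate → catalyst + right-handed product (k = 22.0 M⁻² h⁻¹)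
    left-handed substrate ⇌ right-handed substrate (k = 0.110 h⁻¹)
    partner + catalyst + left-handed substrate → catalyst + left-handed product (k = 440 M⁻² h⁻¹)

The noon K is 9.27 times the interconversion constant 0.11 h⁻¹, and the flask's opening K′ is 2.32 times it. Scaled by the 42% of partner left in the flask at 15.0 h, the reckoned K′ comes to 0.107 h⁻¹, level with 0.11 h⁻¹.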